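**Plan**

1. Retrosynthesis: one move undoes the O1–C2 bond of ring C together with the three aryl–prenyl bonds (C8 and C6 of ring A, C3' of ring B). This turns the target into an isomer, a (2R,3S)-epoxychalcone whose three phenol oxygens carry 2-methylbut-3-en-2-yl (1,1-dimethylallyl) groups. The epoxide is then taken back to the E-enone, the enone is cut at Cα=Cβ (aldol), and the aryl–O bonds are cut to two fluorobenzonitriles and one tertiary allylic alcohol.
2. Enabling feature: every phenol oxygen of the target (O1 on C8a, the 7-OH, the 4'-OH) has a prenyl group on the ring carbon next to it (C8, C6, C3'), the imprint of an aromatic Claisen rearrangement. O1 is also linked through C8a–C4a–C4(=O)–C3(OH) to benzylic C2, so an epoxide across C2–C3 lies within reach of O1 for a 6-endo opening.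
3. Forward: the ring A ketone and the ring B aldehyde arise by SNAr with one tertiary alkoxide, a Claisen–Schmidt condensation joins them, and the enone is epoxidised asymmetrically. One thermal operation then moves all three allyl groups from oxygen to carbon and closes ring C last, with no protecting group left to remove.
4. Stereochemistry: C3 is Cα of the epoxide, set by the chiral lanthanum catalyst and not touched again. C2 arises by inversion at Cβ in the ring closure, which gives the 2,3-trans (2R,3R) isomer.

Key step: step 7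

Remark on the chemistry: the target SMILES is read as the (2R,3R), 2,3-trans dihydroflavonol. Flavanone numbering is used for the target, and primed locants 2'–6' denote ring A in the open-chain (chalcone) compounds.

**Route**

Step 1
Reactants: 1 2,4-difluorobenzonitrile; 2 2-methylbut-3-en-2-ol
Product: 4 2,4-bis[(2-methylbut-3-en-2-yl)oxy]benzonitrile, via 4-monoether 3 (not isolated)
Conditions: NaH (2.5 equiv), 2 (2.6 equiv), THF–DMF, 0 °C; then 1, 0 → 50 °C
Reagents that add atoms: none
Why: Twofold nucleophilic aromatic substitution (SNAr) of fluoride by the sodium tertiary alkoxide should work because both fluorines are activated (para, then ortho) by the slim nitrile group, which leaves room for the bulky ortho ether and avoids alkylating a chelated ortho-hydroxy ketone with a tertiary electrophile.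

Step 2
Reactants: 4 2,4-bis[(2-methylbut-3-en-2-yl)oxy]benzonitrile
Product: 6 1-{2,4-bis[(2-methylbut-3-en-2-yl)oxy]phenyl}ethan-1-one, via N-lithio ketimine 5 (not isolated)
Conditions: MeLi (1.3 equiv), Et2O–THF, −30 → 0 °C; aq. NH4Cl; then 10% aq. citric acid, THF, 0 °C → rt
Reagents that add atoms: methyllithium, [Li]C; water, O
Why: Addition of an organolithium to an aryl nitrile stops at the N-lithio ketimine, so no tertiary alcohol can form, and cold dilute carboxylic acid should hydrolyse the ketimine to the methyl ketone without ionising the tertiary allyl aryl ethers.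

Step 3
Reactants: 7 4-fluorobenzonitrile; 2 2-methylbut-3-en-2-ol
Product: 8 4-[(2-methylbut-3-en-2-yl)oxy]benzonitrile
Conditions: NaH (1.2 equiv), 2 (1.3 equiv), DMF, 0 °C → rt
Reagents that add atoms: none
Why: SNAr of a fluoride para to a nitrile by a tertiary alkoxide is a well-precedented reaction type, and the product ether is stable to the basic medium.

Step 4
Reactants: 8 4-[(2-methylbut-3-en-2-yl)oxy]benzonitrile
Product: 10 4-[(2-methylbut-3-en-2-yl)oxy]benzaldehyde, via N-alumino aldimine 9 (not isolated)
Conditions: i-Bu2AlH (1.2 equiv), toluene, −78 °C; MeOH; aq. potassium sodium tartrate (KNaC4H4O6), then 10% aq. citric acid, 0 °C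
Reagents that add atoms: water, O
Why: Partial reduction of a nitrile with i-Bu2AlH delivers one hydride to give an N-alumino aldimine that is stable at −78 °C and is hydrolysed to the aldehyde on mild aqueous work-up, conditions the tertiary allyl ether should tolerate.

Step 5
Reactants: 6 1-{2,4-bis[(2-methylbut-3-en-2-yl)oxy]phenyl}ethan-1-one; 10 4-[(2-methylbut-3-en-2-yl)oxy]benzaldehyde
Product: 12 (E)-1-{2,4-bis[(2-methylbut-3-en-2-yl)oxy]phenyl}-3-{4-[(2-methylbut-3-en-2-yl)oxy]phenyl}prop-2-en-1-one, via aldol adduct 11 (not isolated)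
Conditions: KOH (3 equiv), EtOH, rt
Reagents that add atoms: none
Why: Claisen–Schmidt condensation of a methyl ketone with a non-enolisable aldehyde, followed by E1cB dehydration of the aldol, should give the thermodynamically favoured E-enone, and all three ethers are inert to hydroxide.

Step 6
Reactants: 12 (E)-1-{2,4-bis[(2-methylbut-3-en-2-yl)oxy]phenyl}-3-{4-[(2-methylbut-3-en-2-yl)oxy]phenyl}prop-2-en-1-one
Product: 13 {2,4-bis[(2-methylbut-3-en-2-yl)oxy]phenyl}[(2R,3S)-3-{4-[(2-methylbut-3-en-2-yl)oxy]phenyl}oxiran-2-yl]methanone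
Conditions: La(O-i-Pr)3 (10 mol%), (S)-BINOL (10 mol%), Ph3As=O (10 mol%), t-BuOOH (1.5 equiv, decane), 4 Å molecular sieves, THF, rt; filtration through Et3N-deactivated silica
Reagents that add atoms: tert-butyl hydroperoxide, CC(C)(C)OO
Why: In this catalytic asymmetric Weitz–Scheffer (nucleophilic) epoxidation a lanthanum-bound peroxide adds to Cβ of the carbonyl-coordinated enone and closes to the trans epoxide, the (S)-BINOL ligand selecting the enone face that should give the 2R,3S isomer (the sense known for chalcone itself with this catalyst family), while the three isolated vinyl groups are inert to a nucleophilic oxidant.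

Step 7
Reactants: 13 {2,4-bis[(2-methylbut-3-en-2-yl)oxy]phenyl}[(2R,3S)-3-{4-[(2-methylbut-3-en-2-yl)oxy]phenyl}oxiran-2-yl]methanone
Product: 17 lespeflorin B3 [(2R,3R)-3,7-dihydroxy-2-[4-hydroxy-3-(3-methylbut-2-en-1-yl)phenyl]-6,8-bis(3-methylbut-2-en-1-yl)-2,3-dihydro-4H-chromen-4-one], via 2'-phenol epoxide 14 (not isolated), via bis-ether flavanonol 15 (not isolated), via mono-ether flavanonol 16 (not isolated)
Conditions: degassed o-xylene (0.01 M), PhNEt2 (0.5 equiv, acid scavenger), 130–135 °C, sealed tube, Ar, dark
Reagents that add atoms: none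
Why: Proposed new method: three thermal [3,3] shifts of aryl 1,1-dimethylallyl ethers (ortho-Claisen rearrangement, each dienone then tautomerising to the phenol) should move every tertiary O-allyl group to the neighbouring ring carbon as a prenyl group, and the shift at O-2' frees the phenol that opens the epoxide at its benzylic carbon to form the O1–C2 bond. The closest known reaction types are the Claisen rearrangement of 1,1-dimethylallyl aryl ethers to ortho-prenylphenols and the cyclisation of 2'-hydroxychalcone epoxides to trans-dihydroflavonols, which are coupled here in one operation that has not been shown on an epoxychalcone. Ring C closes in the 6-endo mode at Cβ, which should be favoured over 5-exo attack at Cα because the para-alkoxyphenyl group stabilises positive charge at the benzylic carbon. C2 is formed with inversion at Cβ (S to R) under control of the epoxide configuration and C3 is the untouched Cα (R), so the 2,3-trans isomer results, and even a looser cation-like opening should close to the diequatorial trans product. The regioselectivity needed on ring A is secured because O-2' has only C3' (later C8) as a free ortho position, O-4' should go to C5' (later C6) since C3' is flanked by both ether oxygens and then blocked, and O-4 of ring B has two equivalent ortho positions. The crowded, acyl-activated O-2' ether should rearrange first, so the epoxide is consumed while ring B is still an ether and cannot open to a quinone methide.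

**Compound list**

1 | 2,4-difluorobenzonitrile | N#Cc1ccc(F)cc1F | starting material
2 | 2-methylbut-3-en-2-ol | C=CC(C)(C)O | starting material
3 | 2-fluoro-4-[(2-methylbut-3-en-2-yl)oxy]benzonitrile (para substitution expected first) | N#Cc1ccc(OC(C)(C)C=C)cc1F | intermediate
4 | 2,4-bis[(2-methylbut-3-en-2-yl)oxy]benzonitrile | N#Cc1ccc(OC(C)(C)C=C)cc1OC(C)(C)C=C | intermediate
5 | N-lithio-1-{2,4-bis[(2-methylbut-3-en-2-yl)oxy]phenyl}ethan-1-imine | CC(=N[Li])c1ccc(OC(C)(C)C=C)cc1OC(C)(C)C=C | intermediate
6 | 1-{2,4-bis[(2-methylbut-3-en-2-yl)oxy]phenyl}ethan-1-one | CC(=O)c1ccc(OC(C)(C)C=C)cc1OC(C)(C)C=C | intermediate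
7 | 4-fluorobenzonitrile | N#Cc1ccc(F)cc1 | starting material
8 | 4-[(2-methylbut-3-en-2-yl)oxy]benzonitrile | N#Cc1ccc(OC(C)(C)C=C)cc1 | intermediate
9 | N-(diisobutylalumanyl)-1-{4-[(2-methylbut-3-en-2-yl)oxy]phenyl}methanimine | CC(C)C[Al](CC(C)C)N=Cc1ccc(OC(C)(C)C=C)cc1 | intermediate
10 | 4-[(2-methylbut-3-en-2-yl)oxy]benzaldehyde | O=Cc1ccc(OC(C)(C)C=C)cc1 | intermediate
11 | 1-{2,4-bis[(2-methylbut-3-en-2-yl)oxy]phenyl}-3-hydroxy-3-{4-[(2-methylbut-3-en-2-yl)oxy]phenyl}propan-1-one (racemic aldol) | C=CC(C)(C)Oc1ccc(C(O)CC(=O)c2ccc(OC(C)(C)C=C)cc2OC(C)(C)C=C)cc1 | intermediate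
12 | (E)-1-{2,4-bis[(2-methylbut-3-en-2-yl)oxy]phenyl}-3-{4-[(2-methylbut-3-en-2-yl)oxy]phenyl}prop-2-en-1-one | C=CC(C)(C)Oc1ccc(/C=C/C(=O)c2ccc(OC(C)(C)C=C)cc2OC(C)(C)C=C)cc1 | intermediate
13 | {2,4-bis[(2-methylbut-3-en-2-yl)oxy]phenyl}[(2R,3S)-3-{4-[(2-methylbut-3-en-2-yl)oxy]phenyl}oxiran-2-yl]methanone (trans epoxide) | O=C(c1ccc(OC(C)(C)C=C)cc1OC(C)(C)C=C)[C@@H]1O[C@H]1c1ccc(OC(C)(C)C=C)cc1 | intermediate
14 | {2-hydroxy-4-[(2-methylbut-3-en-2-yl)oxy]-3-(3-methylbut-2-en-1-yl)phenyl}[(2R,3S)-3-{4-[(2-methylbut-3-en-2-yl)oxy]phenyl}oxiran-2-yl]methanone | O=C(c1ccc(OC(C)(C)C=C)c(CC=C(C)C)c1O)[C@@H]1O[C@H]1c1ccc(OC(C)(C)C=C)cc1 | intermediate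
15 | (2R,3R)-3-hydroxy-7-[(2-methylbut-3-en-2-yl)oxy]-2-{4-[(2-methylbut-3-en-2-yl)oxy]phenyl}-8-(3-methylbut-2-en-1-yl)-2,3-dihydro-4H-chromen-4-one | C=CC(C)(C)Oc1ccc([C@H]2Oc3c(ccc(OC(C)(C)C=C)c3CC=C(C)C)C(=O)[C@@H]2O)cc1 | intermediate
16 | (2R,3R)-3,7-dihydroxy-2-{4-[(2-methylbut-3-en-2-yl)oxy]phenyl}-6,8-bis(3-methylbut-2-en-1-yl)-2,3-dihydro-4H-chromen-4-one | C=CC(C)(C)Oc1ccc([C@H]2Oc3c(cc(CC=C(C)C)c(O)c3CC=C(C)C)C(=O)[C@@H]2O)cc1 | intermediate
17 | lespeflorin B3, (2R,3R)-3,7-dihydroxy-2-[4-hydroxy-3-(3-methylbut-2-en-1-yl)phenyl]-6,8-bis(3-methylbut-2-en-1-yl)-2,3-dihydro-4H-chromen-4-one | CC(C)=CCc1cc([C@H]2Oc3c(cc(CC=C(C)C)c(O)c3CC=C(C)C)C(=O)[C@@H]2O)ccc1O | target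

**Step count**

Total steps: 7. Longest linear sequence: 5 steps (steps 1, 2, 5, 6, 7).

**Steps most likely to fail**

Step 7 (proposed new method). The epoxide may open or rearrange (Meinwald-type aryl or hydride shift) before the O-2' Claisen shift has freed the phenol. The tertiary ethers may lose isoprene instead of rearranging. The O-4' group may migrate to C3' before O-2' has claimed it. The phenol may close 5-exo at Cα. C2 may epimerise by ring opening to a quinone methide once the 4'-OH is free. Fallback with known chemistry, separating the two events: setting out from chalcone 12, thermolysis in degassed o-xylene at 135 °C (aromatic Claisen rearrangement with no epoxide present) should give (E)-1-[2,4-dihydroxy-3,5-bis(3-methylbut-2-en-1-yl)phenyl]-3-[4-hydroxy-3-(3-methylbut-2-en-1-yl)phenyl]prop-2-en-1-one F1. Treatment with MOMCl and NaH in DMF should give its tris(methoxymethyl) ether F2. The lanthanum–BINOL epoxidation of step 6 should give the (2R,3S)-epoxide of the tris(methoxymethyl) ether F3. HCl in MeOH–THF at 40 °C then removes the three acetals, and the freed 2'-phenol opens the protonated epoxide 6-endo with inversion, the known acid-mediated deprotection–cyclisation of 2'-(methoxymethoxy)chalcone epoxides to trans-dihydroflavonols. This comes back to the route at 17.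

Step 6. Oxygen transfer to the hindered, electron-rich enone may be slow, facial selectivity may be poor because the bulky 2'-ether twists the aryl ketone, and the para-alkoxyphenyl epoxide may open on acidic supports during isolation. Fallback by resolution instead of asymmetric catalysis: setting out from 12, achiral Weitz–Scheffer epoxidation (30% aq. H2O2, NaOH, MeOH–THF, 0 °C) should give the racemic trans epoxide, that is 13 together with its enantiomer {2,4-bis[(2-methylbut-3-en-2-yl)oxy]phenyl}[(2S,3R)-3-{4-[(2-methylbut-3-en-2-yl)oxy]phenyl}oxiran-2-yl]methanone F4. The two are separated by preparative chromatography on an amylose tris(3,5-dimethylphenylcarbamate) stationary phase. This comes back to the route at 13.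

Step 1. The second substitution, at the crowded ortho carbon of a ring already deactivated by the first alkoxy group, may stall, and the alkoxide may add to the nitrile. Fallback by O-allylation of a phenol instead of SNAr: setting out from alcohol 2, n-BuLi then Boc2O in THF should give tert-butyl 2-methylbut-3-en-2-yl carbonate F5. Pd(PPh3)4-catalysed decarboxylative O-allylation (Tsuji–Trost type, the phenoxide attacking the more substituted terminus of the 1,1-dimethylallyl palladium intermediate) of commercial 2,4-dihydroxybenzonitrile with F5 in THF at 0 °C should give the bis-ether. This comes back to the route at 4.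

**Further compounds**

F1 | step 7 | (E)-1-[2,4-dihydroxy-3,5-bis(3-methylbut-2-en-1-yl)phenyl]-3-[4-hydroxy-3-(3-methylbut-2-en-1-yl)phenyl]prop-2-en-1-one | CC(C)=CCc1cc(/C=C/C(=O)c2cc(CC=C(C)C)c(O)c(CC=C(C)C)c2O)ccc1O
F2 | step 7 | (E)-1-[2,4-bis(methoxymethoxy)-3,5-bis(3-methylbut-2-en-1-yl)phenyl]-3-[4-(methoxymethoxy)-3-(3-methylbut-2-en-1-yl)phenyl]prop-2-en-1-one | CC(C)=CCc1cc(/C=C/C(=O)c2cc(CC=C(C)C)c(OCOC)c(CC=C(C)C)c2OCOC)ccc1OCOC
F3 | step 7 | [2,4-bis(methoxymethoxy)-3,5-bis(3-methylbut-2-en-1-yl)phenyl]{(2R,3S)-3-[4-(methoxymethoxy)-3-(3-methylbut-2-en-1-yl)phenyl]oxiran-2-yl}methanone | O=C(c1cc(CC=C(C)C)c(OCOC)c(CC=C(C)C)c1OCOC)[C@@H]1O[C@H]1c1ccc(OCOC)c(CC=C(C)C)c1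
F4 | step 6 | {2,4-bis[(2-methylbut-3-en-2-yl)oxy]phenyl}[(2S,3R)-3-{4-[(2-methylbut-3-en-2-yl)oxy]phenyl}oxiran-2-yl]methanone (enantiomer of 13) | O=C(c1ccc(OC(C)(C)C=C)cc1OC(C)(C)C=C)[C@H]1O[C@@H]1c1ccc(OC(C)(C)C=C)cc1
F5 | step 1 | tert-butyl 2-methylbut-3-en-2-yl carbonate | C=CC(C)(C)OC(=O)OC(C)(C)C
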